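**Strategy.** The depside ester between ring A and the ring B C4 oxygen is the obvious late disconnection, so the route rests on building ring B itself. Ring B carries its C1 carboxyl and C6 pentyl on neighbouring carbons (an oct-2-ynoate in disguise) and oxygens on C2 and C4 (a 1,1-dialkoxy-3-silyloxybutadiene spanning C2–C5). One Diels–Alder/aromatisation between benzyl oct-2-ynoate and 1,1-dimethoxy-3-(trimethylsilyloxy)buta-1,3-diene forms C1–C2 and C5–C6, closes ring B and delivers the two oxygens differentiated: C4 as the only free phenol, C2 as a methyl ether. Acylation with unprotected everninic acid, hydrogenolysis and a chelation-directed demethylation finish the synthesis.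

Key step: step 5

Remark: the target has no stereocentre; the alkene geometry of transient compound 7 is immaterial and is left unassigned.

**Step 1**
Reactants: 1 oct-2-ynoic acid
Product: 2 benzyl oct-2-ynoate
Conditions: BnBr, KHCO3, DMF, rt
Reagents that add atoms: benzyl bromide, BrCc1ccccc1
Why: SN2 O-alkylation of the carboxylate under mild bicarbonate base should give the benzyl ester without isomerising the conjugated alkyne to the allenoate.

**Step 2**
Reactants: 3 acetyl chloride; 4 1,1-dichloroethene
Product: 6 4,4-dichlorobut-3-en-2-one, via trichloroketone 5 (not isolated)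
Conditions: AlCl3, CH2Cl2, 0 °C to rt; ice/aq. HCl quench; steam distillation
Reagents that add atoms: none
Why: Friedel–Crafts-type acylation of the CH2 terminus of the dichloroalkene by the acetyl chloride–AlCl3 complex gives 4,4,4-trichlorobutan-2-one, which should lose HCl by β-elimination on steam distillation to the conjugated dichloroenone.

**Step 3**
Reactants: 6 4,4-dichlorobut-3-en-2-one
Product: 8 4,4-dimethoxybut-3-en-2-one, via chloro methoxy enone 7 (not isolated)
Conditions: NaOMe (2.2 equiv), MeOH, 0 °C to rt; distillation
Reagents that add atoms: sodium methoxide, [Na+].[O-]C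
Why: Two successive conjugate addition–elimination events (vinylogous acyl substitution) should replace both β-chlorides by methoxide and give the push–pull ketene acetal.

**Step 4**
Reactants: 8 4,4-dimethoxybut-3-en-2-one
Product: 9 1,1-dimethoxy-3-(trimethylsilyloxy)buta-1,3-diene
Conditions: TMSCl, Et3N, ZnCl2 (cat.), toluene, 40 °C; filtration under Ar, distillation
Reagents that add atoms: chlorotrimethylsilane, C[Si](C)(C)Cl
Why: Soft enolisation of the methyl ketone followed by O-silylation is the standard silyl enol ether formation for vinylogous esters and should give the cross-conjugated 2-silyloxydiene.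

**Step 5**
Reactants: 2 benzyl oct-2-ynoate; 9 1,1-dimethoxy-3-(trimethylsilyloxy)buta-1,3-diene
Product: 12 benzyl 4-hydroxy-2-methoxy-6-pentylbenzoate, via ketal cycloadduct 10 (not isolated), via aryl silyl ether 11 (not isolated)
Conditions: neat, 9 (2.5 equiv), 120–130 °C, sealed tube, Ar; then 1 M HCl, THF, rt
Reagents that add atoms: none
Why: A thermal normal-electron-demand Diels–Alder (4+2) cycloaddition between the electron-rich ketene acetal diene and the electron-poor ynoate gives the cyclohexa-1,4-diene ketal 10, 1,4-elimination of methanol aromatises it to 11, and mild acid cleaves the aryl silyl ether to phenol 12. The closest known reaction type is the benzannulation of 1,1-dialkoxy-3-silyloxybutadienes with acetylenic esters to 4-hydroxy-2-alkoxybenzoates. Ring B is closed in a six-membered (4+2) mode, with C1–C2 and C5–C6 formed in one concerted but asynchronous operation. No stereocentre is created, so only regiochemistry matters: the unsubstituted CH2 terminus of 9, which carries the largest HOMO coefficient through the push of all three oxygens, should bond to the electrophilic β-carbon (C3) of the ynoate and the acetal carbon to the α-carbon. The substrate secures this because the ester and the pentyl chain are the only substituents on the triple bond and polarise it in one direction. Excess diene and strict exclusion of moisture are planned because a single ester makes 2 only a moderate dienophile.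

**Step 6**
Reactants: 13 methyl orsellinate (methyl 2,4-dihydroxy-6-methylbenzoate)
Product: 14 methyl 2-hydroxy-4-methoxy-6-methylbenzoate
Conditions: MeI (1.1 equiv), K2CO3, acetone, reflux
Reagents that add atoms: iodomethane, CI
Why: Williamson O-methylation should be site-selective for the 4-hydroxyl because the 2-hydroxyl is held in a hydrogen bond to the ester carbonyl and is less acidic and more hindered.

**Step 7**
Reactants: 14 methyl 2-hydroxy-4-methoxy-6-methylbenzoate
Product: 15 2-hydroxy-4-methoxy-6-methylbenzoic acid (everninic acid)
Conditions: KOH, DMSO–H2O, 90 °C; then cold 2 M HCl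
Reagents that add atoms: potassium hydroxide, [K+].[OH-]
Why: Saponification of the hindered salicylate ester needs forcing hydroxide in aqueous DMSO, and cold acidification should release the acid without decarboxylation.

**Step 8**
Reactants: 12 benzyl 4-hydroxy-2-methoxy-6-pentylbenzoate; 15 2-hydroxy-4-methoxy-6-methylbenzoic acid
Product: 17 benzyl 4-[(2-hydroxy-4-methoxy-6-methylbenzoyl)oxy]-2-methoxy-6-pentylbenzoate, via mixed anhydride 16 (not isolated)
Conditions: (CF3CO)2O, toluene, 0 °C to rt; aq. NaHCO3 work-up
Reagents that add atoms: none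
Why: Mixed-anhydride esterification: trifluoroacetic anhydride turns the 2,6-disubstituted acid into an acylium equivalent that acylates the only free phenol of 12, while the ring A 2-hydroxyl, chelated to its carbonyl and flanked, should not compete and needs no protecting group.

**Step 9**
Reactants: 17 benzyl 4-[(2-hydroxy-4-methoxy-6-methylbenzoyl)oxy]-2-methoxy-6-pentylbenzoate
Product: 18 4-[(2-hydroxy-4-methoxy-6-methylbenzoyl)oxy]-2-methoxy-6-pentylbenzoic acid
Conditions: H2 (1 atm), Pd/C (10% palladium on carbon), EtOAc, rt
Reagents that add atoms: none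
Why: Catalytic hydrogenolysis should cleave only the benzyl ester, and doing it before the Lewis acid step means BCl3, which also attacks benzyl esters, never generates a benzylating species next to electron-rich ring A.

**Step 10**
Reactants: 18 4-[(2-hydroxy-4-methoxy-6-methylbenzoyl)oxy]-2-methoxy-6-pentylbenzoic acid
Product: 19 2-hydroxy-4-[(2-hydroxy-4-methoxy-6-methylbenzoyl)oxy]-6-pentylbenzoic acid (CNP0313373.0)
Conditions: BCl3 (1 M in CH2Cl2, 4 equiv), CH2Cl2, −78 to 0 °C; ice-water quench
Reagents that add atoms: none
Why: Chelation-directed ether cleavage: boron bound to the ring B carboxyl group forms a six-membered chelate with the ortho C2 methoxy oxygen and chloride removes the methyl by SN2, whereas the ring A 4-methoxy, para to its carbonyl and unable to chelate, should survive at or below 0 °C.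

**Compound list**
1 | oct-2-ynoic acid | CCCCCC#CC(=O)O | starting material
2 | benzyl oct-2-ynoate | CCCCCC#CC(=O)OCc1ccccc1 | intermediate
3 | acetyl chloride | CC(=O)Cl | starting material
4 | 1,1-dichloroethene | C=C(Cl)Cl | starting material
5 | 4,4,4-trichlorobutan-2-one | CC(=O)CC(Cl)(Cl)Cl | intermediate (not isolated)
6 | 4,4-dichlorobut-3-en-2-one | CC(=O)C=C(Cl)Cl | intermediate
7 | 4-chloro-4-methoxybut-3-en-2-one (alkene isomers, unassigned) | CC(=O)C=C(Cl)OC | intermediate (not isolated)
8 | 4,4-dimethoxybut-3-en-2-one | CC(=O)C=C(OC)OC | intermediate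
9 | 1,1-dimethoxy-3-(trimethylsilyloxy)buta-1,3-diene | C=C(O[Si](C)(C)C)C=C(OC)OC | intermediate
10 | benzyl 6,6-dimethoxy-2-pentyl-4-(trimethylsilyloxy)cyclohexa-1,4-diene-1-carboxylate | CCCCCC1=C(C(=O)OCc2ccccc2)C(OC)(OC)C=C(O[Si](C)(C)C)C1 | intermediate (not isolated)
11 | benzyl 2-methoxy-6-pentyl-4-(trimethylsilyloxy)benzoate | CCCCCc1cc(O[Si](C)(C)C)cc(OC)c1C(=O)OCc1ccccc1 | intermediate (not isolated)
12 | benzyl 4-hydroxy-2-methoxy-6-pentylbenzoate | CCCCCc1cc(O)cc(OC)c1C(=O)OCc1ccccc1 | intermediate
13 | methyl orsellinate (methyl 2,4-dihydroxy-6-methylbenzoate) | COC(=O)c1c(C)cc(O)cc1O | starting material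
14 | methyl 2-hydroxy-4-methoxy-6-methylbenzoate | COC(=O)c1c(C)cc(OC)cc1O | intermediate
15 | 2-hydroxy-4-methoxy-6-methylbenzoic acid | Cc1cc(OC)cc(O)c1C(=O)O | intermediate
16 | 2-hydroxy-4-methoxy-6-methylbenzoic trifluoroacetic anhydride | Cc1cc(OC)cc(O)c1C(=O)OC(=O)C(F)(F)F | intermediate (not isolated)
17 | benzyl 4-[(2-hydroxy-4-methoxy-6-methylbenzoyl)oxy]-2-methoxy-6-pentylbenzoate | CCCCCc1cc(OC(=O)c2c(C)cc(OC)cc2O)cc(OC)c1C(=O)OCc1ccccc1 | intermediate
18 | 4-[(2-hydroxy-4-methoxy-6-methylbenzoyl)oxy]-2-methoxy-6-pentylbenzoic acid | CCCCCc1cc(OC(=O)c2c(C)cc(OC)cc2O)cc(OC)c1C(=O)O | intermediate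
19 | 2-hydroxy-4-[(2-hydroxy-4-methoxy-6-methylbenzoyl)oxy]-6-pentylbenzoic acid | CCCCCc1cc(OC(=O)c2c(C)cc(OC)cc2O)cc(O)c1C(=O)O | target

**Step count and risks**
Total step count: 10. Longest linear sequence: 7 (steps 2, 3, 4, 5, 8, 9, 10).

Steps most likely to fail:

Step 5. The heat- and moisture-sensitive diene may be consumed by hydrolysis or self-condensation before it adds to the only moderately activated β-alkyl ynoate, or the adduct may not lose methanol cleanly. The fallback abandons the cycloaddition and builds the ring B ester by classical arene carboxylation. It sets out from acid 15 together with purchased olivetol (5-pentylbenzene-1,3-diol, CCCCCc1cc(O)cc(O)c1) and comes back to the route at target 19. Kolbe–Schmitt-type ortho-carboxylation of olivetol with MeOMgOCO2Me (magnesium methyl carbonate) in DMF at 120 °C should give 2,4-dihydroxy-6-pentylbenzoic acid F1. Carboxylate alkylation with BnBr/KHCO3 in DMF should give benzyl 2,4-dihydroxy-6-pentylbenzoate F2. Trifluoroacetic anhydride coupling with 15 as in step 8 should acylate the 4-hydroxyl, the 2-hydroxyl being hydrogen-bonded to the ester carbonyl, and give benzyl 2-hydroxy-4-[(2-hydroxy-4-methoxy-6-methylbenzoyl)oxy]-6-pentylbenzoate F3. Hydrogenolysis over Pd/C then gives 19 with no ether cleavage at all.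

Step 10. The Lewis acid may over-react, cleaving the non-chelated ring A ether or the depside acyl–oxygen bond, or the demethylation may stop short. The fallback moves the demethylation to the single-ring stage, where neither the depside ester nor a second methoxy group is present, and then relies on hydrogen-bond-controlled site-selective acylation. It sets out from 12 and comes back at 19. Hydrogenolysis of 12 over Pd/C should give 4-hydroxy-2-methoxy-6-pentylbenzoic acid F4. BCl3 in CH2Cl2 should remove the chelated methyl group and give 2,4-dihydroxy-6-pentylbenzoic acid F1. This acid is carried on through benzyl 2,4-dihydroxy-6-pentylbenzoate F2 and the coupled benzyl ester F3 to 19 exactly as in the fallback for step 5.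

Step 8. The unprotected hydroxy acid may self-acylate to oligomeric salicylides, or the phenol may merely be trifluoroacetylated instead of cross-coupled. The fallback masks the ring A hydroxyl and uses a preformed acid chloride. It sets out from 14 and comes back at 18. Benzylation of 14 with BnBr/K2CO3 in DMF at 70 °C should give methyl 2-(benzyloxy)-4-methoxy-6-methylbenzoate F5. Saponification with KOH in aqueous DMSO should give 2-(benzyloxy)-4-methoxy-6-methylbenzoic acid F6. Oxalyl chloride with catalytic DMF should give 2-(benzyloxy)-4-methoxy-6-methylbenzoyl chloride F7. Acylation of 12 with Et3N and catalytic DMAP in CH2Cl2 should give benzyl 4-{[2-(benzyloxy)-4-methoxy-6-methylbenzoyl]oxy}-2-methoxy-6-pentylbenzoate F8. Hydrogenolysis over Pd/C removes both benzyl groups and gives 18.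

**Further compounds**
F1 | step 5 | 2,4-dihydroxy-6-pentylbenzoic acid | CCCCCc1cc(O)cc(O)c1C(=O)O
F2 | step 5 | benzyl 2,4-dihydroxy-6-pentylbenzoate | CCCCCc1cc(O)cc(O)c1C(=O)OCc1ccccc1
F3 | step 5 | benzyl 2-hydroxy-4-[(2-hydroxy-4-methoxy-6-methylbenzoyl)oxy]-6-pentylbenzoate | CCCCCc1cc(OC(=O)c2c(C)cc(OC)cc2O)cc(O)c1C(=O)OCc1ccccc1
F4 | step 10 | 4-hydroxy-2-methoxy-6-pentylbenzoic acid | CCCCCc1cc(O)cc(OC)c1C(=O)O
F5 | step 8 | methyl 2-(benzyloxy)-4-methoxy-6-methylbenzoate | COC(=O)c1c(C)cc(OC)cc1OCc1ccccc1
F6 | step 8 | 2-(benzyloxy)-4-methoxy-6-methylbenzoic acid | Cc1cc(OC)cc(OCc2ccccc2)c1C(=O)O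
F7 | step 8 | 2-(benzyloxy)-4-methoxy-6-methylbenzoyl chloride | Cc1cc(OC)cc(OCc2ccccc2)c1C(=O)Cl
F8 | step 8 | benzyl 4-{[2-(benzyloxy)-4-methoxy-6-methylbenzoyl]oxy}-2-methoxy-6-pentylbenzoate | CCCCCc1cc(OC(=O)c2c(C)cc(OC)cc2OCc2ccccc2)cc(OC)c1C(=O)OCc1ccccc1
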